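(The constants were drawn at random within sensible limits; the flask was simulated.)

The ratio of side product to target in this flask comes from a partner concentration I have to guess, so I start there.

    substrate + coupling partner → target (k1 = 0.14 /M/min)
    substrate + 2 coupling partner → side product (k2 = 2.5 /M²/min)
    coupling partner + target → over-reaction product (k3 = 0.0048 /M/min)
    coupling partner + protic impurity → quenched reagent (k4 = 0.36 /M/min)

substrate 0.050 M; coupling partner 0.0500 M; protic impurity 0.0150 M; time 5.0 d

- the state of affairs at 5.0 d: stopped, and by what, or still going (it is still moving / forward and back rates have come level / the coupling partner has run out first / all of the substrate has reacted)
- amount of target at 5.0 d, in percent of the substrate charged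
- amount of side product at 5.0 d, in percent of the substrate charged

- where a step has two of a species, its rate is k times that concentration squared, and two are used at each turn
- the reaction counts as stopped when no species that holds the substrate changes by six tenths of a point or more over the second half of the time
- run time (flask): 5.0 d

Per molecule of substrate, step 2 over step 1 runs as partner concentration over a single constant, the substrate concentration standing in both rates and cancelling. I call that constant the crossover concentration, the partner level at which the two steps use substrate equally fast, a selectivity factor with a unit:

crossover = k1 / k2 = 0.0560 M

At the charge the ratio is 0.893, but my objection is that the partner falls as it is used. The substrate's half-life by step 1, with the partner held at its charge, is 0.069 d, far shorter than the time, and the partner's 0.0500 M is less than the 0.0650 M that substrate and impurity together could take. I therefore expect it to be the limiting reagent and take its mean as half the charge: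

side product / target = 0.446

Each target costs one partner and each side product two. If the impurity took its whole charge:

target = partner available / (substrate charged × (1 + 2 × ratio)) = 37.0%

That leaves 46.5% of the substrate. The objection here is that the impurity need not be consumed entirely, so I compute the correction. Impurity and substrate see the same partner, so the impurity's fraction left is the substrate's raised to the power

k4 / (k1 × (1 + ratio)) = 1.78

which leaves 25.6% of the impurity. One round of this returns partner to the budget:

target = 41.0%, side product = 18.3%

I commit to these, with step 3 neglected because target's half-life by it, 2.0 d, is longer than the substrate's 0.069 d by step 1, both reckoned with the partner held at its charge.

The forecast says the coupling partner has run out first, with 42.5% (40.5% to 44.5%) of target and 15.8% (14.8% to 16.8%) of side product, holding that “The side product forms mainly early while the partner is concentrated”.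

The simulation of this flask ends thus: the coupling partner has run out first, with 0% of the partner's charge at 5.00 d, 42.1% of target and 16.1% of side product, against my 41.0% and 18.3%. Its ratio is 0.382, which times the crossover means a partner level, averaged over the turnover of step 1, of 0.0214 M, less than my 0.0250 M. In the neighbouring flask charged with 0.020 M of partner, the same half-charge reckoning gives a ratio of 0.179. That flask ends with 19.9% of target and 3.29% of side product, a ratio of 0.165.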